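Ring B, the fully substituted arene shared by the chromanone (ring D) and the seven-membered lactone (ring C), is built from a four-membered ring. An isopropyl semisquarate supplies four ring carbons with all three oxygens; a trisubstituted alkenyllithium supplies the C-methyl carbon and the carbon that will carry the acyl group. On thermolysis the derived cyclobutenone (4-alkenyl, 4-hydroxy, 3-isopropoxy) undergoes ring opening to a dienylketene and 6π closure in one operation, so ring B emerges as a hydroquinone: ring D oxygen para to the diaryl ether oxygen, lactone oxygen (as isopropyl ether) beside the latter, methyl beside the future acyl carbon. Ring D, the diaryl ether and the lactone follow.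

Key step: step 6

Remark on the chemistry: the side-chain carbinol is carried as its racemic TBS ether through the thermolysis and oxidised afterwards. Ring A carries a benzyl ester so that the BCl3 step also frees the acid for lactonisation. The target has no stereocentre, so all intermediates are used as racemates or diastereomer mixtures.

Step 1
Reactants: 1 diisopropyl squarate
Product: 3 3-isopropoxycyclobut-3-ene-1,2-dione (isopropyl semisquarate), via hydroxycyclobutenone 2 (not isolated)
Conditions: LiAlH(OtBu)3, THF, −78 to 0 °C; then conc. HCl (cat.), CH2Cl2, rt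
Reagents that add atoms: water, O
Why: The bulky aluminate should reduce one of the two equivalent carbonyls once (1,2-reduction), and acid then ionises the allylic hydroxyl and hydrolyses the resulting oxocarbenium with loss of isopropanol, a known route to alkoxycyclobutenediones in which the racemic carbinol centre of 2 disappears.

Step 2
Reactants: 4 3-methyl-2-butenal; 5 1-propynylmagnesium bromide
Product: 6 2-methylhept-2-en-5-yn-4-ol (racemic)
Conditions: THF, −78 to 0 °C; aq NH4Cl
Reagents that add atoms: none
Why: Grignard 1,2-addition of the alkynyl reagent to the enal carbonyl should give the propargylic, allylic alcohol, whose new centre is racemic and irrelevant because it is oxidised to the ketone later.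

Step 3
Reactants: 6 2-methylhept-2-en-5-yn-4-ol
Product: 7 4-(tert-butyldimethylsilyloxy)-2-methylhept-2-en-5-yne (racemic)
Conditions: TBSCl, imidazole, DMF, rt
Reagents that add atoms: tert-butyldimethylsilyl chloride, CC(C)(C)[Si](C)(C)Cl
Why: Imidazole-promoted silylation of a secondary alcohol (silyl ether formation) is routine and touches no other group.

Step 4
Reactants: 7 4-(tert-butyldimethylsilyloxy)-2-methylhept-2-en-5-yne
Product: 9 (E)-4-(tert-butyldimethylsilyloxy)-2-iodo-6-methylhepta-2,5-diene (racemic; iodine trans to the silyloxy-bearing carbon), via alkenylzirconocene 8 (not isolated)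
Conditions: Cp2Zr(H)Cl (excess), THF, 50 °C; then I2, 0 °C
Reagents that add atoms: iodine, II
Why: Syn hydrozirconation of the methyl alkyne should, after equilibration with excess reagent, place zirconium on the less hindered methyl-bearing carbon, and iodinolysis with retention then gives the E alkenyl iodide (hydrozirconation–iodination), the trisubstituted alkene being inert.

Step 5
Reactants: 9 (E)-4-(tert-butyldimethylsilyloxy)-2-iodo-6-methylhepta-2,5-diene; 3 3-isopropoxycyclobut-3-ene-1,2-dione
Product: 11 4-hydroxy-3-isopropoxy-4-[(E)-4-(tert-butyldimethylsilyloxy)-6-methylhepta-2,5-dien-2-yl]cyclobut-2-enone (mixture of diastereomers), via alkenyllithium 10 (not isolated)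
Conditions: t-BuLi (2 equiv), Et2O, −78 °C; then 3, THF, −78 °C; aq NH4Cl
Reagents that add atoms: none
Why: Iodine–lithium exchange with retention of alkene geometry followed by 1,2-addition to the ketone-like carbonyl of 3 (the other carbonyl is a deactivated vinylogous ester) is the known regioselective organolithium addition to alkoxycyclobutenediones; the new carbinol centre forms without control and is lost in step 6.

Step 6
Reactants: 11 4-hydroxy-3-isopropoxy-4-[(E)-4-(tert-butyldimethylsilyloxy)-6-methylhepta-2,5-dien-2-yl]cyclobut-2-enone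
Product: 14 6-isopropoxy-2-methyl-3-[1-(tert-butyldimethylsilyloxy)-3-methylbut-2-enyl]benzene-1,4-diol (racemic), via dienylketene 12 (not isolated), via cyclohexadienone 13 (not isolated)
Conditions: toluene (0.01 M, degassed), 110 °C, argon
Reagents that add atoms: none
Why: Thermal conrotatory 4π opening of the C1–C4 bond of the cyclobutenone should give dienylketene 12, whose ketene carbon and alkene terminus are joined by a thermal disrotatory 6π electrocyclisation to cyclohexadienone 13, which enolises to hydroquinone 14; this is the Moore rearrangement of a 4-alkenyl-4-hydroxycyclobutenone, a known thermal ring expansion. Ring B is closed as an all-carbon six-membered ring by this 6π electrocyclic closure, which forms the C–C bond between the carbon of the future ring D oxygen and the carbon that will carry the acyl group. No stereocentre survives in the ring, and the side-chain carbinol stays racemic until it is oxidised. The step needs the alkenyl group to turn inward on ring opening, which the outward preference of the C4 hydroxyl donor secures, and it needs the terminus substituent to point away from the ketene, which the E alkene from step 4 secures. The substitution pattern is fixed by connectivity alone: the isopropoxy carbon becomes the lactone-oxygen carbon, the ketene carbonyl becomes the ring D phenol, and the carbinol carbon becomes the diaryl ether phenol flanked by methyl and isopropoxy. High dilution and exclusion of air should keep the ketene from intermolecular capture and the hydroquinone from oxidation.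

Step 7
Reactants: 14 6-isopropoxy-2-methyl-3-[1-(tert-butyldimethylsilyloxy)-3-methylbut-2-enyl]benzene-1,4-diol
Product: 16 2-isopropoxy-6-methyl-5-(3-methylbut-2-enoyl)cyclohexa-2,5-diene-1,4-dione, via triol 15 (not isolated)
Conditions: TBAF, AcOH, THF, 0 °C, argon; then MnO2 (excess), CH2Cl2, rt
Reagents that add atoms: none
Why: Buffered fluoride should cleave the silyl ether, and MnO2 then oxidises the hydroquinone to the quinone and the allylic alcohol to the enone (desilylation followed by MnO2 oxidation), which removes the only stereocentre and avoids isolating the ionisable triol.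

Step 8
Reactants: 16 2-isopropoxy-6-methyl-5-(3-methylbut-2-enoyl)cyclohexa-2,5-diene-1,4-dione
Product: 18 6-hydroxy-7-isopropoxy-2,2,5-trimethylchroman-4-one, via acylhydroquinone 17 (not isolated)
Conditions: Na2S2O4, THF/H2O, rt; then K2CO3 to pH 9–10, rt, argon
Reagents that add atoms: none
Why: Dithionite reduction of the quinone followed by base-promoted 6-endo oxa-Michael addition of the phenol ortho to the enone is the usual route from o-hydroxyaryl prenyl ketones to 2,2-dimethylchromanones; only that hydroxyl can reach the enone, so the para hydroxyl stays free.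

Step 9
Reactants: 19 3-fluoro-5-methylanisole
Product: 20 4-bromo-3-fluoro-5-methylanisole
Conditions: NBS, MeCN, 0 °C to rt
Reagents that add atoms: N-bromosuccinimide, O=C1CCC(=O)N1Br
Why: Electrophilic aromatic bromination with NBS in acetonitrile should go para to the methoxy group, the site that lies between fluorine and methyl.

Step 10
Reactants: 20 4-bromo-3-fluoro-5-methylanisole
Product: 22 3-bromo-2-fluoro-6-methoxy-4-methylbenzaldehyde, via aryllithium 21 (not isolated)
Conditions: LiN(iPr)2, THF, −78 °C; DMF, −78 °C; aq HCl
Reagents that add atoms: N,N-dimethylformamide, CN(C)C=O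
Why: Directed ortho-metalation removes the most acidic ring proton, flanked by fluorine and methoxy, and DMF formylates the aryllithium, which at −78 °C should neither lose LiF nor exchange with the bromide.

Step 11
Reactants: 22 3-bromo-2-fluoro-6-methoxy-4-methylbenzaldehyde
Product: 23 benzyl 2-fluoro-3-formyl-4-methoxy-6-methylbenzoate
Conditions: Pd(OAc)2 (cat.), Xantphos, CO (1 atm), BnOH, Et3N, toluene, 90 °C
Reagents that add atoms: carbon monoxide, [C-]#[O+]; benzyl alcohol, OCc1ccccc1
Why: Palladium-catalysed alkoxycarbonylation of the aryl bromide (oxidative addition, CO insertion, alcoholysis of the acylpalladium) tolerates the aldehyde and leaves the C–F bond intact.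

Step 12
Reactants: 18 6-hydroxy-7-isopropoxy-2,2,5-trimethylchroman-4-one; 23 benzyl 2-fluoro-3-formyl-4-methoxy-6-methylbenzoate
Product: 24 benzyl 3-formyl-2-[(7-isopropoxy-2,2,5-trimethyl-4-oxochroman-6-yl)oxy]-4-methoxy-6-methylbenzoate
Conditions: K2CO3, DMF, 50 °C, argon
Reagents that add atoms: none
Why: Nucleophilic aromatic substitution by addition–elimination should work because the fluoride is activated by an ortho formyl and an ortho ester group, while both donor groups of ring A sit meta to the leaving group.

Step 13
Reactants: 24 benzyl 3-formyl-2-[(7-isopropoxy-2,2,5-trimethyl-4-oxochroman-6-yl)oxy]-4-methoxy-6-methylbenzoate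
Product: 25 3-formyl-4-hydroxy-2-[(7-hydroxy-2,2,5-trimethyl-4-oxochroman-6-yl)oxy]-6-methylbenzoic acid
Conditions: BCl3 (excess), CH2Cl2, −78 to 0 °C; aq NaHCO3 then dilute HCl
Reagents that add atoms: none
Why: BCl3 cleaves aryl isopropyl ethers, methyl ethers chelated to an ortho carbonyl and benzyl esters (Lewis acid dealkylation with chloride as nucleophile), while the diaryl ether and the vinylogous-ester oxygen of ring D should survive at low temperature.

Step 14
Reactants: 25 3-formyl-4-hydroxy-2-[(7-hydroxy-2,2,5-trimethyl-4-oxochroman-6-yl)oxy]-6-methylbenzoic acid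
Product: 26 mollicellin A
Conditions: DCC, THF (0.005 M), rt
Reagents that add atoms: none
Why: Carbodiimide activation of the hindered acid and attack by the neighbouring ring B phenol should close the seven-membered lactone (lactonisation of a 2-(2-hydroxyphenoxy)benzoic acid, the standard depsidone closure) under neutral conditions that avoid a base-induced Smiles rearrangement; the chelated ring A phenol is para to the acid and cannot cyclise.

Compound list
1 | diisopropyl squarate (3,4-diisopropoxycyclobut-3-ene-1,2-dione) | CC(C)OC1=C(OC(C)C)C(=O)C1=O | starting material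
2 | 4-hydroxy-2,3-diisopropoxycyclobut-2-en-1-one (racemic) | CC(C)OC1=C(OC(C)C)C(=O)C1O | intermediate
3 | 3-isopropoxycyclobut-3-ene-1,2-dione | CC(C)OC1=CC(=O)C1=O | intermediate
4 | 3-methyl-2-butenal | CC(C)=CC=O | starting material
5 | 1-propynylmagnesium bromide | CC#C[Mg]Br | starting material
6 | 2-methylhept-2-en-5-yn-4-ol (racemic) | CC#CC(O)C=C(C)C | intermediate
7 | 4-(tert-butyldimethylsilyloxy)-2-methylhept-2-en-5-yne (racemic) | CC#CC(O[Si](C)(C)C(C)(C)C)C=C(C)C | intermediate
8 | (E)-[4-(tert-butyldimethylsilyloxy)-6-methylhepta-2,5-dien-2-yl]zirconocene chloride | Cl[Zr](C1C=CC=C1)(C1C=CC=C1)/C(C)=C/C(O[Si](C)(C)C(C)(C)C)C=C(C)C | intermediate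
9 | (E)-4-(tert-butyldimethylsilyloxy)-2-iodo-6-methylhepta-2,5-diene (racemic) | I/C(C)=C/C(O[Si](C)(C)C(C)(C)C)C=C(C)C | intermediate
10 | (E)-[4-(tert-butyldimethylsilyloxy)-6-methylhepta-2,5-dien-2-yl]lithium | [Li]/C(C)=C/C(O[Si](C)(C)C(C)(C)C)C=C(C)C | intermediate
11 | 4-hydroxy-3-isopropoxy-4-[(E)-4-(tert-butyldimethylsilyloxy)-6-methylhepta-2,5-dien-2-yl]cyclobut-2-enone (diastereomer mixture) | O=C1C=C(OC(C)C)C1(O)/C(C)=C/C(O[Si](C)(C)C(C)(C)C)C=C(C)C | intermediate
12 | dienylketene: 4-hydroxy-3-isopropoxy-5,9-dimethyl-7-(tert-butyldimethylsilyloxy)deca-1,3,5,8-tetraen-1-one, alkenyl group cis to the ketenyl carbon | O=C=C/C(OC(C)C)=C(/O)\C(C)=C\C(O[Si](C)(C)C(C)(C)C)C=C(C)C | intermediate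
13 | 4-hydroxy-3-isopropoxy-5-methyl-6-[1-(tert-butyldimethylsilyloxy)-3-methylbut-2-enyl]cyclohexa-2,4-dienone | O=C1C=C(OC(C)C)C(O)=C(C)C1C(O[Si](C)(C)C(C)(C)C)C=C(C)C | intermediate
14 | 6-isopropoxy-2-methyl-3-[1-(tert-butyldimethylsilyloxy)-3-methylbut-2-enyl]benzene-1,4-diol (racemic) | CC(C)Oc1cc(O)c(C(O[Si](C)(C)C(C)(C)C)C=C(C)C)c(C)c1O | intermediate
15 | 3-(1-hydroxy-3-methylbut-2-enyl)-6-isopropoxy-2-methylbenzene-1,4-diol (racemic) | CC(C)Oc1cc(O)c(C(O)C=C(C)C)c(C)c1O | intermediate
16 | 2-isopropoxy-6-methyl-5-(3-methylbut-2-enoyl)cyclohexa-2,5-diene-1,4-dione | CC(C)OC1=CC(=O)C(C(=O)C=C(C)C)=C(C)C1=O | intermediate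
17 | 1-(3,6-dihydroxy-4-isopropoxy-2-methylphenyl)-3-methylbut-2-en-1-one | CC(C)Oc1cc(O)c(C(=O)C=C(C)C)c(C)c1O | intermediate
18 | 6-hydroxy-7-isopropoxy-2,2,5-trimethylchroman-4-one | CC(C)Oc1cc2OC(C)(C)CC(=O)c2c(C)c1O | intermediate
19 | 3-fluoro-5-methylanisole | COc1cc(C)cc(F)c1 | starting material
20 | 4-bromo-3-fluoro-5-methylanisole | COc1cc(C)c(Br)c(F)c1 | intermediate
21 | (3-bromo-2-fluoro-6-methoxy-4-methylphenyl)lithium | COc1cc(C)c(Br)c(F)c1[Li] | intermediate
22 | 3-bromo-2-fluoro-6-methoxy-4-methylbenzaldehyde | COc1cc(C)c(Br)c(F)c1C=O | intermediate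
23 | benzyl 2-fluoro-3-formyl-4-methoxy-6-methylbenzoate | COc1cc(C)c(C(=O)OCc2ccccc2)c(F)c1C=O | intermediate
24 | benzyl 3-formyl-2-[(7-isopropoxy-2,2,5-trimethyl-4-oxochroman-6-yl)oxy]-4-methoxy-6-methylbenzoate | CC(C)Oc1cc2OC(C)(C)CC(=O)c2c(C)c1Oc1c(C=O)c(OC)cc(C)c1C(=O)OCc1ccccc1 | intermediate
25 | 3-formyl-4-hydroxy-2-[(7-hydroxy-2,2,5-trimethyl-4-oxochroman-6-yl)oxy]-6-methylbenzoic acid | Cc1cc(O)c(C=O)c(Oc2c(O)cc3OC(C)(C)CC(=O)c3c2C)c1C(=O)O | intermediate
26 | mollicellin A | Cc1cc(O)c(C=O)c2c1C(=O)Oc1cc3c(c(C)c1O2)C(=O)CC(C)(C)O3 | target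

Total step count: 14
Longest linear sequence: 10 steps (steps 2, 3, 4, 5, 6, 7, 8, 12, 13, 14; from 4 to 26)

Steps most likely to fail

Step 6. The nascent hydroquinone may lose silanol from the o-hydroxybenzylic, allylic position (o-quinone methide formation and oxa-6π closure to a 2H-chromene), or the ketene may be captured by phenolic product before it cyclises. The fallback sets out from 11 and returns at 18. The side chain is brought to the ketone level before ring B is formed: 11 is desilylated with HF·pyridine in THF/pyridine to 4-hydroxy-4-[(E)-4-hydroxy-6-methylhepta-2,5-dien-2-yl]-3-isopropoxycyclobut-2-enone F1, and MnO2 oxidises the bis-allylic alcohol to 4-hydroxy-3-isopropoxy-4-[(E)-6-methyl-4-oxohepta-2,5-dien-2-yl]cyclobut-2-enone F2. Thermolysis of F2 in toluene should then give acylhydroquinone 17 directly, which has no ionisable benzylic oxygen and closes to 18 under the K2CO3 treatment of step 8.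

Step 7. The free benzylic, allylic carbinol may ionise while ring B is still an electron-rich hydroquinone (dehydration to the chromene), or the acylquinone may be attacked by fluoride or acetate. The fallback sets out from 14 and returns at 16, and it reverses the order of events. MnO2 first converts 14 into 2-isopropoxy-6-methyl-5-[1-(tert-butyldimethylsilyloxy)-3-methylbut-2-enyl]cyclohexa-2,5-diene-1,4-dione F3, in which the benzylic position is no longer activated. Aqueous HF in MeCN then gives 5-(1-hydroxy-3-methylbut-2-enyl)-2-isopropoxy-6-methylcyclohexa-2,5-diene-1,4-dione F4, and a second MnO2 oxidation gives 16.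

Step 12. The intermolecular substitution between a phenoxide flanked by methyl and isopropoxy and a fluoride flanked by two ortho groups may be too slow, and aldol condensation of the chromanone methylene with the aldehyde or base-induced opening of ring D may compete. The fallback sets out from 18 and 22 and returns at 26. It forms the ester first and closes the diaryl ether intramolecularly:
- BCl3 converts 18 into 6,7-dihydroxy-2,2,5-trimethylchroman-4-one F5.
- Pd(OAc)2/Xantphos-catalysed hydroxycarbonylation of 22 (CO, H2O, Et3N) gives 2-fluoro-3-formyl-4-methoxy-6-methylbenzoic acid F6.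
- TFAA-mediated esterification at the less hindered and more acidic 7-hydroxyl gives 6-hydroxy-2,2,5-trimethyl-4-oxochroman-7-yl 2-fluoro-3-formyl-4-methoxy-6-methylbenzoate F7.
- K2CO3 in DMF closes the seven-membered ring by intramolecular substitution of fluoride to give mollicellin A methyl ether F8.
- BCl3 removes the chelated methyl ether to give 26.

Further compounds
F1 | step 6 | 4-hydroxy-4-[(E)-4-hydroxy-6-methylhepta-2,5-dien-2-yl]-3-isopropoxycyclobut-2-enone | O=C1C=C(OC(C)C)C1(O)/C(C)=C/C(O)C=C(C)C
F2 | step 6 | 4-hydroxy-3-isopropoxy-4-[(E)-6-methyl-4-oxohepta-2,5-dien-2-yl]cyclobut-2-enone | O=C1C=C(OC(C)C)C1(O)/C(C)=C/C(=O)C=C(C)C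
F3 | step 7 | 2-isopropoxy-6-methyl-5-[1-(tert-butyldimethylsilyloxy)-3-methylbut-2-enyl]cyclohexa-2,5-diene-1,4-dione | CC(C)OC1=CC(=O)C(C(O[Si](C)(C)C(C)(C)C)C=C(C)C)=C(C)C1=O
F4 | step 7 | 5-(1-hydroxy-3-methylbut-2-enyl)-2-isopropoxy-6-methylcyclohexa-2,5-diene-1,4-dione | CC(C)OC1=CC(=O)C(C(O)C=C(C)C)=C(C)C1=O
F5 | step 12 | 6,7-dihydroxy-2,2,5-trimethylchroman-4-one | Cc1c(O)c(O)cc2OC(C)(C)CC(=O)c12
F6 | step 12 | 2-fluoro-3-formyl-4-methoxy-6-methylbenzoic acid | COc1cc(C)c(C(=O)O)c(F)c1C=O
F7 | step 12 | 6-hydroxy-2,2,5-trimethyl-4-oxochroman-7-yl 2-fluoro-3-formyl-4-methoxy-6-methylbenzoate | COc1cc(C)c(C(=O)Oc2cc3OC(C)(C)CC(=O)c3c(C)c2O)c(F)c1C=O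
F8 | step 12 | mollicellin A methyl ether | COc1cc(C)c2C(=O)Oc3cc4OC(C)(C)CC(=O)c4c(C)c3Oc2c1C=O
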